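**Remark on numbering.** Germacrane numbering is used for locants in the text: ring C1–C10, Z alkene C1=C10 with methyl on C10, epoxide C4–C5 with methyl on C4, OH on C6, isopropyl on C7 (C11–C13), aroyloxy on C8. Systematic names are in the compound list.

## The problem

Compound 34 is a single ten-membered carbocycle with no second ring to template its closure, so any end-to-end cyclisation has to overcome both entropy and transannular strain. It carries a Z-trisubstituted C1=C10 alkene and five contiguous stereocentres: a trisubstituted (4S,5S)-epoxide with quaternary C4, the free (6R)-carbinol, the (7S)-isopropyl methine and the (8R)-aroyloxy carbinol. Drawn as a zigzag from C4 to C9, the epoxide oxygen, O6 and O8 lie on one side and the isopropyl group on the other. The C6 hydroxyl is the natural control element. As an allylic alcohol next to a C4=C5 alkene whose C4 methyl is cis to C6, it can steer epoxidation to the threo face; as the β-hydroxyl of a C8 ketone it can direct hydride 1,3-syn. Only C6 and C7 therefore need absolute control from outside. The fragile parts are the epoxide and any 1(10),4-diene precursor (acid opens the one and cyclises the other across the ring), the aryl ester (base), a C8 ketone with its epimerisable C7 neighbour, and the Z geometry at C1=C10. The enabling feature is that C6 lies between C5, an alkene carbon once the epoxide is traced back to C4=C5, and C7 with its three-carbon branch. Written with an isopropenyl group, O6–C6–C7–C11=C12 is a homoallylic alcohol with a vinyl group on the carbinol carbon, the retron of a [2,3]-Wittig shift. Joining O6 to C12 gives a 13-membered diallylic ether that is achiral when C8 is a ketal, which eases ring formation but leaves the absolute configuration to a reagent.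

## Retrosynthesis

**Ester.** The acyl C–O bond at C8 of 34 is cut to give epoxy diol 32 and 3,4,5-trimethoxybenzoyl chloride 33. Placing the ester last spares it every hydride and base. Carrying a differentiated O8 from earlier would make C8 a stereocentre before the ring exists and destroy the symmetry the key step relies on. The forward step must choose C8–OH (CH2 neighbour) over C6–OH (between the epoxide and C7).

**Epoxide.** Removing the oxirane oxygen from 32 gives diene diol 31. Epoxidising late keeps the acid-labile oxirane away from ketal hydrolysis. The forward step needs C4=C5 over C1=C10 and the threo face; the allylic C6 hydroxyl supplies both.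

**C8 carbinol.** The C8–H bond of 31 is cut to β-hydroxy ketone 29, and 29 is masked as dioxolane 28. A chelate-controlled 1,3-syn reduction lets C6 set C8. The required triad (6,8-syn with the isopropyl group anti to both) corresponds to an all-equatorial six-membered chelate, so the reduction is matched.

**Isopropyl group and enantiopurity.** The isopropyl group of 28 is traced to the isopropenyl group of 24, which the sigmatropic step leaves behind. Because a chiral base is unlikely to give complete enantioselection, the alcohol passes through camphanates 27 and 26, made with (1S,4R)-camphanic chloride 25, so that the minor enantiomer can be removed as a diastereomer.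

**Key disconnection.** In 24 the C6–C7 bond is cut and O6 is joined to C12, giving the achiral 13-membered ether 22. The alternatives on the same ring (alkylation at C8–C9, carbonyl addition at C5–C6, olefination at C1=C10) all close a ten-membered ring end-to-end. This cut instead contracts an easily made 13-membered ring and sets C6 and C7 together. The precursor has no stereocentre, three alkenes of fixed geometry and a ketal. The forward reaction needs lithiation at C6 and not C12, a choice between the two enantiotopic C6 hydrogens, and a Z C7=C11 alkene.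

**Macrocyclic ether.** The C6–O bond of 22 is cut to hydroxy chloride 21. This bond is chosen over C12–O because the electrophile is then an unhindered geranyl-type chloride.

**Z C7=C11 alkene and ketal.** Compound 21 comes from chloro ester 20, alcohol 18 and silyl ether 17 by functional-group changes. The dioxolane of 17 is traced to dithiane 15 and ethylene glycol 16. The C7=C11 alkene of 15 is cut to aldehyde 14 and phosphonate 7. A Z-selective olefination is preferred to allylic oxidation of a prenyl terminus, which would give the E isomer.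

**C8–C9 bond.** Aldehyde 14 is traced through ester 13 to allylic bromide 11 and ethyl 1,3-dithiane-2-carboxylate 12. C8 must be an acyl-anion equivalent at the ketone oxidation level. The ester-activated dithiane is alkylated with a mild base and brings C7 with it.

**Z C1=C10 alkene and the C2–C6 unit.** Bromide 11 comes from alcohol 9 and enoate 8, and 8 from aldehyde 6 and the same phosphonate 7. Aldehyde 6 is geraniol 1 with its distal alkene cleaved, via silyl ether 3 and epoxide 4. Geraniol supplies C2–C6, the E C4=C5 alkene and the C4 methyl in one piece. Joining two five-carbon units by allylic sulfone alkylation was weighed and set aside: it needs more steps and a hard-to-differentiate symmetric-looking diol.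

## Roads not taken

**Alternative 1:** Cut C3–C4 and the C5–O bond of the epoxide in an open chain. The organomagnesium reagent from bromide A2, transmetalated with CeCl3, would add to the methyl ketone of α-chloro ketone A3 anti to chlorine (Cornforth-type dipole control). The alkoxide would then displace chloride at C5 with inversion to give epoxide A1.
- Merits: convergent; the quaternary C4 and the epoxide are set stereospecifically; C5–C7 come from auxiliary-based acyclic chemistry with secure absolute configuration; O6 and O8 carry different protecting groups.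
- Weak points: the ten-membered ring is still open and must be closed at C8–C9 in the presence of the epoxide, with C8 still to be made a stereocentre. A Nozaki–Hiyama-type allylation there tends to bond at the γ-carbon. Cornforth selectivity is less dependable for a methyl ketone with a β-silyloxy group than for aldehydes, and the α-chloro ketone can epimerise.
- Comparison: this road is better on absolute stereocontrol and on differentiating the two hydroxyls. The chosen plan answers with the camphanate purification and a steric bias in the last acylation. It is stronger where alternative 1 is weakest: the ring is formed by a ring-size-matched contraction, and the epoxide appears only in the penultimate step.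

**Alternative 2:** Reconnect C5–C10 into a cyclohexane and cut C2–C3. The potassium alkoxide of all-cis cyclohexanol A5 (KH, 18-crown-6) would undergo anionic oxy-Cope rearrangement. The C1=C10 enolate would be trapped with PhNTf2 as enol triflate A4, and a methyl cross-coupling would follow.
- Merits: ring expansion solves the medium-ring problem without high dilution, at least as well as the chosen contraction; the C6–C8 triad is built on a six-membered ring; O6 and O8 are differentiated.
- Weak points: A5 is a pentasubstituted all-cis cyclohexanol with two extra stereocentres (C5, C10) that are made only to be destroyed. The 1(10)Z,4E geometry depends on a single transition-state geometry. The triflate adds a coupling step. The methoxymethyl ether must be removed with acid before the epoxide can be tolerated.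
- Comparison: ring formation is as good or better, and enantiocontrol would come from the cyclohexane synthesis. The chosen plan sets two stereocentres instead of five, fixes alkene geometry by olefination and not by a pericyclic transition state, and starts from geraniol.

**Alternative 3:** Cut C5–C6 and C4–CH3. Ni(cod)2 (zerovalent nickel) with a small N-heterocyclic carbene and ZnMe2 would couple the aldehyde of ynal A7 with the terminal alkyne carbon and deliver methyl to C4, giving allylic alcohol A6.
- Merits: the most direct road; the ring, the E-trisubstituted alkene and the C6 carbinol arise in one step; O8 is already silylated, which beats the selective acylation of the chosen plan; C7 and C8 come from asymmetric aldol chemistry.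
- Weak points: the cyclisation must be endo-selective at a terminal alkyne. The exo mode would give a nine-membered ring with an exocyclic alkene. Ten-membered closures of this kind are less established than larger ones. The C6 configuration rests on 1,2-induction from an α-branched, epimerisable aldehyde. ZnMe2 can add directly to the aldehyde.
- Comparison: shorter and better in absolute control. The chosen plan has precedent at exactly this ring size and sets the C6/C7 relationship by a dependable sigmatropic rule (Z alkene gives syn).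

Key step: step 15

**Remark on the amide.** Which antipode of the lithium amide removes the C6 pro-S hydrogen cannot be derived from first principles for this ring. The two antipodes are equally available, and the first run shows which of them delivers the drawn series.

## Route

Step 1
Reactants: 1 geraniol; 2 tert-butyl(chloro)diphenylsilane
Product: 3 tert-butyl{[(2E)-3,7-dimethylocta-2,6-dien-1-yl]oxy}diphenylsilane
Conditions: imidazole, DMF, 0 °C → rt
Reagents that add atoms: tert-butyl(chloro)diphenylsilane 2, CC(C)(C)[Si](Cl)(c1ccccc1)c1ccccc1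
Why: Standard silylation of a primary allylic alcohol; this silyl ether should survive periodic acid, hydride, strong base and the acid released in step 10, yet is removed by fluoride.

Step 2
Reactants: 3 tert-butyl{[(2E)-3,7-dimethylocta-2,6-dien-1-yl]oxy}diphenylsilane
Product: 4 tert-butyl{[(2E)-5-(3,3-dimethyloxiran-2-yl)-3-methylpent-2-en-1-yl]oxy}diphenylsilane
Conditions: mCPBA (1.0 equiv), CH2Cl2, −20 → 0 °C
Reagents that add atoms: 3-chloroperoxybenzoic acid, OOC(=O)c1cccc(Cl)c1
Why: Prilezhaev epoxidation; the distal alkene is the more electron-rich because the 2,3-alkene is deactivated by the allylic silyloxy group, and the new stereocentre is lost in the next step.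

Step 3
Reactants: 4 tert-butyl{[(2E)-5-(3,3-dimethyloxiran-2-yl)-3-methylpent-2-en-1-yl]oxy}diphenylsilane
Product: 6 (4E)-6-[(tert-butyldiphenylsilyl)oxy]-4-methylhex-4-enal, via vicinal diol 5 (not isolated)
Conditions: H5IO6, THF–H2O, 0 °C
Reagents that add atoms: none
Why: Periodic acid opens the epoxide to the glycol and cleaves it in the same flask (Malaprade cleavage), removing the terminal three carbons as acetone and leaving the E alkene untouched.

Step 4
Reactants: 6 (4E)-6-[(tert-butyldiphenylsilyl)oxy]-4-methylhex-4-enal; 7 methyl 2-[bis(2,2,2-trifluoroethoxy)phosphoryl]propanoate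
Product: 8 methyl (2Z,6E)-8-[(tert-butyldiphenylsilyl)oxy]-2,6-dimethylocta-2,6-dienoate
Conditions: KN(SiMe3)2, 18-crown-6, THF, −78 °C
Reagents that add atoms: methyl 2-[bis(2,2,2-trifluoroethoxy)phosphoryl]propanoate 7, COC(=O)C(C)P(=O)(OCC(F)(F)F)OCC(F)(F)F
Why: Still–Gennari olefination; the electron-poor phosphonate with a dissociated potassium ion eliminates faster than the adducts equilibrate, so the kinetic Z enoate should dominate, fixing the Z C1=C10 geometry.

Step 5
Reactants: 8 methyl (2Z,6E)-8-[(tert-butyldiphenylsilyl)oxy]-2,6-dimethylocta-2,6-dienoate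
Product: 9 (2Z,6E)-8-[(tert-butyldiphenylsilyl)oxy]-2,6-dimethylocta-2,6-dien-1-ol
Conditions: i-Bu2AlH (2.2 equiv), CH2Cl2, −78 °C; aq. KNaC4H4O6
Reagents that add atoms: none
Why: 1,2-Reduction of an enoate to the allylic alcohol with an aluminium hydride; alkene geometry is not affected.

Step 6
Reactants: 9 (2Z,6E)-8-[(tert-butyldiphenylsilyl)oxy]-2,6-dimethylocta-2,6-dien-1-ol
Product: 11 {[(2E,6Z)-8-bromo-3,7-dimethylocta-2,6-dien-1-yl]oxy}(tert-butyl)diphenylsilane, via allylic mesylate 10 (not isolated)
Conditions: MsCl, Et3N, THF, −40 °C; then LiBr, −40 → 0 °C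
Reagents that add atoms: lithium bromide, [Li+].[Br-]
Why: Mesylation then SN2 displacement by bromide (Finkelstein type) at low temperature is the usual way to a neryl-type bromide without allylic transposition or loss of Z geometry.

Step 7
Reactants: 11 {[(2E,6Z)-8-bromo-3,7-dimethylocta-2,6-dien-1-yl]oxy}(tert-butyl)diphenylsilane; 12 ethyl 1,3-dithiane-2-carboxylate
Product: 13 ethyl 2-[(2Z,6E)-8-[(tert-butyldiphenylsilyl)oxy]-2,6-dimethylocta-2,6-dien-1-yl]-1,3-dithiane-2-carboxylate
Conditions: NaH, DMF–toluene, 0 °C → rt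
Reagents that add atoms: ethyl 1,3-dithiane-2-carboxylate 12, CCOC(=O)C1SCCCS1
Why: C-Alkylation of the sodium enolate of an ester-activated dithiane (acyl-anion equivalent for C8) by SN2 at the primary allylic bromide; no alkyllithium is needed next to the allylic silyl ether, and the ester is the latent C7 aldehyde.

Step 8
Reactants: 13 ethyl 2-[(2Z,6E)-8-[(tert-butyldiphenylsilyl)oxy]-2,6-dimethylocta-2,6-dien-1-yl]-1,3-dithiane-2-carboxylate
Product: 14 2-[(2Z,6E)-8-[(tert-butyldiphenylsilyl)oxy]-2,6-dimethylocta-2,6-dien-1-yl]-1,3-dithiane-2-carbaldehyde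
Conditions: i-Bu2AlH (1.1 equiv), toluene, −78 °C; aq. KNaC4H4O6
Reagents that add atoms: none
Why: Partial reduction of a hindered α,α-bis(alkylthio) ester; the tetrahedral aluminium hemiacetal should persist at −78 °C and give the aldehyde only on work-up.

Step 9
Reactants: 14 2-[(2Z,6E)-8-[(tert-butyldiphenylsilyl)oxy]-2,6-dimethylocta-2,6-dien-1-yl]-1,3-dithiane-2-carbaldehyde; 7 methyl 2-[bis(2,2,2-trifluoroethoxy)phosphoryl]propanoate
Product: 15 methyl (2Z)-3-{2-[(2Z,6E)-8-[(tert-butyldiphenylsilyl)oxy]-2,6-dimethylocta-2,6-dien-1-yl]-1,3-dithian-2-yl}-2-methylprop-2-enoate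
Conditions: KN(SiMe3)2, 18-crown-6, THF, −78 → −40 °C
Reagents that add atoms: methyl 2-[bis(2,2,2-trifluoroethoxy)phosphoryl]propanoate 7, COC(=O)C(C)P(=O)(OCC(F)(F)F)OCC(F)(F)F
Why: Second Still–Gennari olefination on a non-enolisable aldehyde; it places the ester carbon (future C12) cis to C8, the Z C7=C11 geometry on which the relative configuration of step 15 depends.

Step 10
Reactants: 15 methyl (2Z)-3-{2-[(2Z,6E)-8-[(tert-butyldiphenylsilyl)oxy]-2,6-dimethylocta-2,6-dien-1-yl]-1,3-dithian-2-yl}-2-methylprop-2-enoate; 16 ethane-1,2-diol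
Product: 17 methyl (2Z)-3-{2-[(2Z,6E)-8-[(tert-butyldiphenylsilyl)oxy]-2,6-dimethylocta-2,6-dien-1-yl]-1,3-dioxolan-2-yl}-2-methylprop-2-enoate
Conditions: PhI(O2CCF3)2, HOCH2CH2OH (excess), MeCN, 0 °C; then aq. NaHCO3
Reagents that add atoms: ethane-1,2-diol 16, OCCO
Why: Oxidative dethioacetalisation with hypervalent iodine in the presence of a diol; sulfur activation gives a thionium ion that the glycol captures twice, so the dioxolane forms without the free ketone, whose Z enoate and β,γ-alkene could otherwise isomerise.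

Step 11
Reactants: 17 methyl (2Z)-3-{2-[(2Z,6E)-8-[(tert-butyldiphenylsilyl)oxy]-2,6-dimethylocta-2,6-dien-1-yl]-1,3-dioxolan-2-yl}-2-methylprop-2-enoate
Product: 18 methyl (2Z)-3-{2-[(2Z,6E)-8-hydroxy-2,6-dimethylocta-2,6-dien-1-yl]-1,3-dioxolan-2-yl}-2-methylprop-2-enoate
Conditions: Bu4NF, THF, 0 °C → rt
Reagents that add atoms: none
Why: Fluoride-induced desilylation; ketal and enoate are stable to these conditions.

Step 12
Reactants: 18 methyl (2Z)-3-{2-[(2Z,6E)-8-hydroxy-2,6-dimethylocta-2,6-dien-1-yl]-1,3-dioxolan-2-yl}-2-methylprop-2-enoate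
Product: 20 methyl (2Z)-3-{2-[(2Z,6E)-8-chloro-2,6-dimethylocta-2,6-dien-1-yl]-1,3-dioxolan-2-yl}-2-methylprop-2-enoate, via allylic mesylate 19 (not isolated)
Conditions: MsCl, 2,4,6-collidine, LiCl, DMF, 0 °C
Reagents that add atoms: lithium chloride, [Li+].[Cl-]
Why: One-flask mesylation and SN2 displacement by chloride, the standard route to geranyl-type chlorides without transposition; the ester still masks C12, so the two chain ends stay differentiated.

Step 13
Reactants: 20 methyl (2Z)-3-{2-[(2Z,6E)-8-chloro-2,6-dimethylocta-2,6-dien-1-yl]-1,3-dioxolan-2-yl}-2-methylprop-2-enoate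
Product: 21 (2Z)-3-{2-[(2Z,6E)-8-chloro-2,6-dimethylocta-2,6-dien-1-yl]-1,3-dioxolan-2-yl}-2-methylprop-2-en-1-ol
Conditions: i-Bu2AlH (2.2 equiv), CH2Cl2, −78 °C; aq. KNaC4H4O6
Reagents that add atoms: none
Why: The electrophilic aluminium hydride reduces the enoate at −78 °C without touching a primary allylic chloride or a dioxolane; the neutral tartrate work-up avoids acid, which would cyclise the Z γ-hydroxy ketal to a furan.

Step 14
Reactants: 21 (2Z)-3-{2-[(2Z,6E)-8-chloro-2,6-dimethylocta-2,6-dien-1-yl]-1,3-dioxolan-2-yl}-2-methylprop-2-en-1-ol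
Product: 22 (6Z,11E,15Z)-7,12,16-trimethyl-1,4,9-trioxaspiro[4.12]heptadeca-6,11,15-triene
Conditions: NaH, THF, reflux, slow addition (final ≤ 0.005 M)
Reagents that add atoms: none
Why: Intramolecular Williamson etherification (13-exo-tet SN2 of a primary alkoxide on an unhindered primary allylic chloride) under high dilution; two Z alkenes and the ketal pre-bend the chain, and 13-membered diallylic ethers have been closed this way.

Step 15
Reactants: 22 (6Z,11E,15Z)-7,12,16-trimethyl-1,4,9-trioxaspiro[4.12]heptadeca-6,11,15-triene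
Product: 24 (6S,7S,8E,12Z)-9,13-dimethyl-6-(prop-1-en-2-yl)-1,4-dioxaspiro[4.9]tetradeca-8,12-dien-7-ol, via C6-lithiated ether 23 (not isolated)
Conditions: C2-symmetric [PhCH(Me)]2NLi (3 equiv, from the amine and n-BuLi; the antipode that gives 6S,7S), THF, −40 → 0 °C
Reagents that add atoms: none
Why: The amide should remove the C6 pro-S hydrogen to give α-oxy allyllithium 23, which undergoes a concerted suprafacial [2,3]-sigmatropic shift through a five-membered envelope (C6, O, C12, C11, C7), forming C6–C7 as O–C12 breaks, with inversion at the lithiated carbon. The closest known reaction type is the [2,3]-Wittig ring contraction of 13-membered diallylic and allyl propargyl ethers to cyclodecenols, the latter also run with chiral lithium amides. Both reacting termini are ring atoms, so the ten-membered carbocycle closes transannularly by excision of the oxygen and C11–C12 from the 13-membered ring, and no high dilution is needed. C6 is set by the amide's choice between the two enantiotopic C6 hydrogens (retention on lithiation, inversion in the shift). C7 is set relative to C6 by the Z C7=C11 geometry: with the C5 vinyl substituent exo on the envelope, a Z alkene leads to the syn product, that is, hydroxyl and isopropenyl cis on the new ring. The step needs lithiation at C6 over C12, the [2,3] over the [1,2] pathway, and enantiotopic discrimination. C6 is flanked by a CH= carbon and is unhindered, whereas C12 is flanked by fully substituted C11 and screened by the cis spiro-dioxolane; a C12 anion would also have to bond to fully substituted C4 and build a quaternary centre, so under the reversible amide conditions the C6 pathway should drain the mixture, and low temperature disfavours the radical-pair [1,2] route. The product is expected enantioenriched but not pure, and step 16 completes the enantiopurity.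

Step 16
Reactants: 24 (6S,7S,8E,12Z)-9,13-dimethyl-6-(prop-1-en-2-yl)-1,4-dioxaspiro[4.9]tetradeca-8,12-dien-7-ol; 25 (1S,4R)-camphanic chloride
Product: 26 (6S,7S,8E,12Z)-9,13-dimethyl-6-(prop-1-en-2-yl)-1,4-dioxaspiro[4.9]tetradeca-8,12-dien-7-yl (1S,4R)-camphanate
Conditions: Et3N, DMAP (cat.), CH2Cl2, 0 °C → rt; separation of diastereomers (crystallisation or chromatography)
Reagents that add atoms: (1S,4R)-camphanic chloride 25, ClC(=O)[C@@]12CC[C@@](C)(C(=O)O1)C2(C)C
Why: Acylation turns the residual enantiomer into a diastereomeric camphanate that can be removed, so 26 should be stereochemically homogeneous; the acid chloride has no epimerisable centre.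

Step 17
Reactants: 26 (6S,7S,8E,12Z)-9,13-dimethyl-6-(prop-1-en-2-yl)-1,4-dioxaspiro[4.9]tetradeca-8,12-dien-7-yl (1S,4R)-camphanate
Product: 27 (6S,7S,8E,12Z)-9,13-dimethyl-6-(propan-2-yl)-1,4-dioxaspiro[4.9]tetradeca-8,12-dien-7-yl (1S,4R)-camphanate
Conditions: H2 (1 atm), RhCl(PPh3)3 (cat.), benzene–EtOH, rt
Reagents that add atoms: none
Why: Homogeneous hydrogenation with this rhodium complex strongly prefers the less substituted alkene, so the 1,1-disubstituted isopropenyl group should be saturated while both trisubstituted ring alkenes remain; no stereocentre is formed.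

Step 18
Reactants: 27 (6S,7S,8E,12Z)-9,13-dimethyl-6-(propan-2-yl)-1,4-dioxaspiro[4.9]tetradeca-8,12-dien-7-yl (1S,4R)-camphanate
Product: 28 (6S,7S,8E,12Z)-9,13-dimethyl-6-(propan-2-yl)-1,4-dioxaspiro[4.9]tetradeca-8,12-dien-7-ol
Conditions: K2CO3 (cat.), MeOH, rt → 40 °C
Reagents that add atoms: none
Why: Base-catalysed transesterification releases the alcohol; the ketal and alkenes are inert and neither C6 nor C7 can epimerise here.

Step 19
Reactants: 28 (6S,7S,8E,12Z)-9,13-dimethyl-6-(propan-2-yl)-1,4-dioxaspiro[4.9]tetradeca-8,12-dien-7-ol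
Product: 29 (3Z,7E,9S,10S)-9-hydroxy-3,7-dimethyl-10-(propan-2-yl)cyclodeca-3,7-dien-1-one
Conditions: PPTS (cat.), acetone–H2O, 40 °C
Reagents that add atoms: water, O
Why: Mild acid-catalysed ketal hydrolysis with a pyridinium salt, chosen to be too weak to ionise the allylic C6–O bond, protonate the ring alkenes or enolise toward C7.

Step 20
Reactants: 29 (3Z,7E,9S,10S)-9-hydroxy-3,7-dimethyl-10-(propan-2-yl)cyclodeca-3,7-dien-1-one
Product: 31 (1R,2R,3S,4E,8Z)-5,9-dimethyl-2-(propan-2-yl)cyclodeca-4,8-diene-1,3-diol, via diethylboron chelate 30 (not isolated)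
Conditions: Et2BOMe, THF–MeOH, −78 °C; NaBH4; then AcOH, MeOH (evaporation)
Reagents that add atoms: none
Why: Narasaka–Prasad reduction; the boron chelate of the β-hydroxy ketone takes external hydride axially to give the 1,3-syn diol, so C6 sets C8 as R. The required triad places C5, the isopropyl group and C9 all equatorial on the chelate, a matched case.

Step 21
Reactants: 31 (1R,2R,3S,4E,8Z)-5,9-dimethyl-2-(propan-2-yl)cyclodeca-4,8-diene-1,3-diol
Product: 32 (1S,2R,3R,4R,6Z,10S)-6,10-dimethyl-3-(propan-2-yl)-11-oxabicyclo[8.1.0]undec-6-ene-2,4-diol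
Conditions: VO(acac)2 (cat.), t-BuOOH (1.1 equiv), CH2Cl2, 0 °C → rt
Reagents that add atoms: tert-butyl hydroperoxide, CC(C)(C)OO
Why: Hydroxyl-directed epoxidation; the allylic C6 hydroxyl delivers the vanadium-bound peroxide to C4=C5 much faster than the homoallylic C8 hydroxyl can to C1=C10. With H6 eclipsing the alkene to avoid A(1,3) strain with the cis C4 methyl, the hydroxyl sits on the outer face of the ring, so oxygen should arrive threo, giving the (4S,5S) epoxide.

Step 22
Reactants: 32 (1S,2R,3R,4R,6Z,10S)-6,10-dimethyl-3-(propan-2-yl)-11-oxabicyclo[8.1.0]undec-6-ene-2,4-diol; 33 3,4,5-trimethoxybenzoyl chloride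
Product: 34 (1S,2R,3S,4R,6Z,10S)-2-hydroxy-6,10-dimethyl-3-(propan-2-yl)-11-oxabicyclo[8.1.0]undec-6-en-4-yl 3,4,5-trimethoxybenzoate
Conditions: pyridine, DMAP (cat.), CH2Cl2, 0 °C
Reagents that add atoms: 3,4,5-trimethoxybenzoyl chloride 33, COc1cc(C(=O)Cl)cc(OC)c1OC
Why: Nucleophilic acyl transfer should go to the C8 hydroxyl, which has a CH2 neighbour, in preference to the C6 hydroxyl, which is flanked by the epoxide and C7 and hydrogen-bonded to the epoxide oxygen; the mild base leaves the epoxide intact.

## Compound list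

1 | geraniol, (2E)-3,7-dimethylocta-2,6-dien-1-ol | CC(C)=CCC/C(C)=C/CO | starting material
2 | tert-butyl(chloro)diphenylsilane | CC(C)(C)[Si](Cl)(c1ccccc1)c1ccccc1 | starting material
3 | tert-butyl{[(2E)-3,7-dimethylocta-2,6-dien-1-yl]oxy}diphenylsilane | CC(C)=CCC/C(C)=C/CO[Si](c1ccccc1)(c1ccccc1)C(C)(C)C | intermediate
4 | tert-butyl{[(2E)-5-(3,3-dimethyloxiran-2-yl)-3-methylpent-2-en-1-yl]oxy}diphenylsilane (racemic at the oxirane) | CC1(C)OC1CC/C(C)=C/CO[Si](c1ccccc1)(c1ccccc1)C(C)(C)C | intermediate
5 | (6E)-8-[(tert-butyldiphenylsilyl)oxy]-2,6-dimethyloct-6-ene-2,3-diol (racemic, not isolated) | CC(C)(O)C(O)CC/C(C)=C/CO[Si](c1ccccc1)(c1ccccc1)C(C)(C)C | intermediate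
6 | (4E)-6-[(tert-butyldiphenylsilyl)oxy]-4-methylhex-4-enal | O=CCC/C(C)=C/CO[Si](c1ccccc1)(c1ccccc1)C(C)(C)C | intermediate
7 | methyl 2-[bis(2,2,2-trifluoroethoxy)phosphoryl]propanoate | COC(=O)C(C)P(=O)(OCC(F)(F)F)OCC(F)(F)F | starting material
8 | methyl (2Z,6E)-8-[(tert-butyldiphenylsilyl)oxy]-2,6-dimethylocta-2,6-dienoate | COC(=O)/C(C)=C\CC/C(C)=C/CO[Si](c1ccccc1)(c1ccccc1)C(C)(C)C | intermediate
9 | (2Z,6E)-8-[(tert-butyldiphenylsilyl)oxy]-2,6-dimethylocta-2,6-dien-1-ol | OC/C(C)=C\CC/C(C)=C/CO[Si](c1ccccc1)(c1ccccc1)C(C)(C)C | intermediate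
10 | (2Z,6E)-8-[(tert-butyldiphenylsilyl)oxy]-2,6-dimethylocta-2,6-dien-1-yl methanesulfonate (not isolated) | CS(=O)(=O)OC/C(C)=C\CC/C(C)=C/CO[Si](c1ccccc1)(c1ccccc1)C(C)(C)C | intermediate
11 | {[(2E,6Z)-8-bromo-3,7-dimethylocta-2,6-dien-1-yl]oxy}(tert-butyl)diphenylsilane | BrC/C(C)=C\CC/C(C)=C/CO[Si](c1ccccc1)(c1ccccc1)C(C)(C)C | intermediate
12 | ethyl 1,3-dithiane-2-carboxylate | CCOC(=O)C1SCCCS1 | starting material
13 | ethyl 2-[(2Z,6E)-8-[(tert-butyldiphenylsilyl)oxy]-2,6-dimethylocta-2,6-dien-1-yl]-1,3-dithiane-2-carboxylate | CCOC(=O)C1(C/C(C)=C\CC/C(C)=C/CO[Si](c2ccccc2)(c2ccccc2)C(C)(C)C)SCCCS1 | intermediate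
14 | 2-[(2Z,6E)-8-[(tert-butyldiphenylsilyl)oxy]-2,6-dimethylocta-2,6-dien-1-yl]-1,3-dithiane-2-carbaldehyde | O=CC1(C/C(C)=C\CC/C(C)=C/CO[Si](c2ccccc2)(c2ccccc2)C(C)(C)C)SCCCS1 | intermediate
15 | methyl (2Z)-3-{2-[(2Z,6E)-8-[(tert-butyldiphenylsilyl)oxy]-2,6-dimethylocta-2,6-dien-1-yl]-1,3-dithian-2-yl}-2-methylprop-2-enoate | COC(=O)/C(C)=C\C1(C/C(C)=C\CC/C(C)=C/CO[Si](c2ccccc2)(c2ccccc2)C(C)(C)C)SCCCS1 | intermediate
16 | ethane-1,2-diol | OCCO | starting material
17 | methyl (2Z)-3-{2-[(2Z,6E)-8-[(tert-butyldiphenylsilyl)oxy]-2,6-dimethylocta-2,6-dien-1-yl]-1,3-dioxolan-2-yl}-2-methylprop-2-enoate | COC(=O)/C(C)=C\C1(C/C(C)=C\CC/C(C)=C/CO[Si](c2ccccc2)(c2ccccc2)C(C)(C)C)OCCO1 | intermediate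
18 | methyl (2Z)-3-{2-[(2Z,6E)-8-hydroxy-2,6-dimethylocta-2,6-dien-1-yl]-1,3-dioxolan-2-yl}-2-methylprop-2-enoate | COC(=O)/C(C)=C\C1(C/C(C)=C\CC/C(C)=C/CO)OCCO1 | intermediate
19 | methyl (2Z)-3-{2-[(2Z,6E)-2,6-dimethyl-8-(methylsulfonyloxy)octa-2,6-dien-1-yl]-1,3-dioxolan-2-yl}-2-methylprop-2-enoate (not isolated) | COC(=O)/C(C)=C\C1(C/C(C)=C\CC/C(C)=C/COS(C)(=O)=O)OCCO1 | intermediate
20 | methyl (2Z)-3-{2-[(2Z,6E)-8-chloro-2,6-dimethylocta-2,6-dien-1-yl]-1,3-dioxolan-2-yl}-2-methylprop-2-enoate | COC(=O)/C(C)=C\C1(C/C(C)=C\CC/C(C)=C/CCl)OCCO1 | intermediate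
21 | (2Z)-3-{2-[(2Z,6E)-8-chloro-2,6-dimethylocta-2,6-dien-1-yl]-1,3-dioxolan-2-yl}-2-methylprop-2-en-1-ol | OC/C(C)=C\C1(C/C(C)=C\CC/C(C)=C/CCl)OCCO1 | intermediate
22 | (6Z,11E,15Z)-7,12,16-trimethyl-1,4,9-trioxaspiro[4.12]heptadeca-6,11,15-triene (13-membered ether, C8 as dioxolane) | C/C1=C/C2(OCCO2)C/C(C)=C\CC/C(C)=C/COC1 | intermediate
23 | (10S)-10-lithio derivative of 22 (lithium on germacrane C6, not isolated) | C/C1=C/C2(OCCO2)C/C(C)=C\CC/C(C)=C/[C@H]([Li])OC1 | intermediate
24 | (6S,7S,8E,12Z)-9,13-dimethyl-6-(prop-1-en-2-yl)-1,4-dioxaspiro[4.9]tetradeca-8,12-dien-7-ol | O1CCOC12C/C(C)=C\CC/C(C)=C/[C@H](O)[C@@H]2C(C)=C | intermediate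
25 | (1S,4R)-camphanic chloride, (1S,4R)-4,7,7-trimethyl-3-oxo-2-oxabicyclo[2.2.1]heptane-1-carbonyl chloride | ClC(=O)[C@@]12CC[C@@](C)(C(=O)O1)C2(C)C | starting material
26 | (6S,7S,8E,12Z)-9,13-dimethyl-6-(prop-1-en-2-yl)-1,4-dioxaspiro[4.9]tetradeca-8,12-dien-7-yl (1S,4R)-camphanate | O1CCOC12C/C(C)=C\CC/C(C)=C/[C@H](OC(=O)[C@@]34CC[C@@](C)(C(=O)O3)C4(C)C)[C@@H]2C(C)=C | intermediate
27 | (6S,7S,8E,12Z)-9,13-dimethyl-6-(propan-2-yl)-1,4-dioxaspiro[4.9]tetradeca-8,12-dien-7-yl (1S,4R)-camphanate | O1CCOC12C/C(C)=C\CC/C(C)=C/[C@H](OC(=O)[C@@]34CC[C@@](C)(C(=O)O3)C4(C)C)[C@@H]2C(C)C | intermediate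
28 | (6S,7S,8E,12Z)-9,13-dimethyl-6-(propan-2-yl)-1,4-dioxaspiro[4.9]tetradeca-8,12-dien-7-ol | O1CCOC12C/C(C)=C\CC/C(C)=C/[C@H](O)[C@@H]2C(C)C | intermediate
29 | (3Z,7E,9S,10S)-9-hydroxy-3,7-dimethyl-10-(propan-2-yl)cyclodeca-3,7-dien-1-one | O=C1C/C(C)=C\CC/C(C)=C/[C@H](O)[C@@H]1C(C)C | intermediate
30 | O-diethylboryl chelate of 29 (not isolated) | O=C1C/C(C)=C\CC/C(C)=C/[C@H](OB(CC)CC)[C@@H]1C(C)C | intermediate
31 | (1R,2R,3S,4E,8Z)-5,9-dimethyl-2-(propan-2-yl)cyclodeca-4,8-diene-1,3-diol | O[C@@H]1C/C(C)=C\CC/C(C)=C/[C@H](O)[C@@H]1C(C)C | intermediate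
32 | (1S,2R,3R,4R,6Z,10S)-6,10-dimethyl-3-(propan-2-yl)-11-oxabicyclo[8.1.0]undec-6-ene-2,4-diol | O[C@@H]1C/C(C)=C\CC[C@]2(C)O[C@H]2[C@H](O)[C@@H]1C(C)C | intermediate
33 | 3,4,5-trimethoxybenzoyl chloride | COc1cc(C(=O)Cl)cc(OC)c1OC | starting material
34 | (1S,2R,3S,4R,6Z,10S)-2-hydroxy-6,10-dimethyl-3-(propan-2-yl)-11-oxabicyclo[8.1.0]undec-6-en-4-yl 3,4,5-trimethoxybenzoate | COc1cc(C(=O)O[C@@H]2C/C(C)=C\CC[C@]3(C)O[C@H]3[C@H](O)[C@@H]2C(C)C)cc(OC)c1OC | target

## Step count and least certain steps

Total: 22 steps. Longest linear sequence: 22 steps (geraniol 1 to 34).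

**Step 15 (key step).** A lithium amide is a marginal base for a bis-allylic ether. Lithiation may be slow and need temperatures at which enantiotopic discrimination erodes, the [1,2]-shift appears, and the bulky base is diverted toward C12. Fallback: the approach to absolute configuration changes from asymmetric deprotonation to resolution. Setting out from 22, n-BuLi in THF at −78 °C (the achiral conditions established for 13-membered diallylic ethers) should give racemic material, that is 24 together with its enantiomer, (6R,7R)-9,13-dimethyl-6-(prop-1-en-2-yl)-1,4-dioxaspiro[4.9]tetradeca-8,12-dien-7-ol F1. Acylation of the mixture with 25 as in step 16 then gives 26 and the diastereomeric camphanate of the (6R,7R)-alcohol F2 in equal parts. After separation the route is rejoined at 26.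

**Step 14.** Oligomerisation by intermolecular etherification, together with elimination or SN2′ closure at the allylic chloride, may compete because the nucleophile is the more hindered C12 alkoxide. Fallback: the polarity of the ring closure is reversed. Setting out from 17, reduction with i-Bu2AlH gives the C12 alcohol with the silyl ether still in place, (2Z)-3-{2-[(2Z,6E)-8-[(tert-butyldiphenylsilyl)oxy]-2,6-dimethylocta-2,6-dien-1-yl]-1,3-dioxolan-2-yl}-2-methylprop-2-en-1-ol F3. An Appel reaction (PPh3, CCl4) gives the C12 chloride, tert-butyl{[(2E,6Z)-8-{2-[(1Z)-3-chloro-2-methylprop-1-en-1-yl]-1,3-dioxolan-2-yl}-3,7-dimethylocta-2,6-dien-1-yl]oxy}diphenylsilane F4. Buffered desilylation (Bu4NF, AcOH) gives (2E,6Z)-8-{2-[(1Z)-3-chloro-2-methylprop-1-en-1-yl]-1,3-dioxolan-2-yl}-3,7-dimethylocta-2,6-dien-1-ol F5. The unhindered C6 alkoxide (NaH, high dilution) then closes onto C12, and the route is rejoined at 22.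

**Step 10.** The thionium ion at C8 is flanked by an alkene and an allylic CH2. Proton loss from C9, capture away from C8, or desilylation by the acid released could compete with double capture by the diol. Fallback: the exchange is split in two with a monofunctional alcohol as solvent. Setting out from 15, PhI(O2CCF3)2 in methanol should give the dimethyl ketal, methyl (2Z,6Z,10E)-12-[(tert-butyldiphenylsilyl)oxy]-4,4-dimethoxy-2,6,10-trimethyldodeca-2,6,10-trienoate F6. Acetal exchange with 16 under PPTS catalysis at room temperature then gives 17, where the route is rejoined.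

**Step 19.** Before the hindered ketal has hydrolysed, acid may ionise the allylic C6–O bond, dehydrate the β-hydroxy ketone to a dienone, or trigger transannular cyclisation of the diene. Fallback: the hydroxyl is masked during the acid step. Setting out from 28, silylation (t-BuMe2SiOTf, 2,6-lutidine) gives tert-butyl{[(6S,7S,8E,12Z)-9,13-dimethyl-6-(propan-2-yl)-1,4-dioxaspiro[4.9]tetradeca-8,12-dien-7-yl]oxy}dimethylsilane F7. Hydrolysis as in step 19 gives (3Z,7E,9S,10S)-9-[(tert-butyldimethylsilyl)oxy]-3,7-dimethyl-10-(propan-2-yl)cyclodeca-3,7-dien-1-one F8, whose silyl ether is less readily protonated and lost than the free hydroxyl. Desilylation with HF·pyridine in THF buffered with pyridine returns the route at 29.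

**Step 22.** Site selectivity between the two secondary hydroxyls may be poor, with over-acylation. Fallback: the order of the last two steps is inverted and the diol is activated through tin. Setting out from 31, Bu2SnO in refluxing toluene gives the dibutylstannylene acetal of 31 F9 (not isolated), which is expected to acylate with 33 at the less hindered O8. This gives (1R,2S,3S,4E,8Z)-3-hydroxy-5,9-dimethyl-2-(propan-2-yl)cyclodeca-4,8-dien-1-yl 3,4,5-trimethoxybenzoate F10. Its only free hydroxyl is the allylic one at C6, so epoxidation as in step 21 rejoins the route at 34.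

## Further compounds

F1 | step 15 | (6R,7R,8E,12Z)-9,13-dimethyl-6-(prop-1-en-2-yl)-1,4-dioxaspiro[4.9]tetradeca-8,12-dien-7-ol (enantiomer of 24) | O1CCOC12C/C(C)=C\CC/C(C)=C/[C@@H](O)[C@H]2C(C)=C
F2 | step 15 | (6R,7R,8E,12Z)-9,13-dimethyl-6-(prop-1-en-2-yl)-1,4-dioxaspiro[4.9]tetradeca-8,12-dien-7-yl (1S,4R)-camphanate | O1CCOC12C/C(C)=C\CC/C(C)=C/[C@@H](OC(=O)[C@@]34CC[C@@](C)(C(=O)O3)C4(C)C)[C@H]2C(C)=C
F3 | step 14 | (2Z)-3-{2-[(2Z,6E)-8-[(tert-butyldiphenylsilyl)oxy]-2,6-dimethylocta-2,6-dien-1-yl]-1,3-dioxolan-2-yl}-2-methylprop-2-en-1-ol | OC/C(C)=C\C1(C/C(C)=C\CC/C(C)=C/CO[Si](c2ccccc2)(c2ccccc2)C(C)(C)C)OCCO1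
F4 | step 14 | tert-butyl{[(2E,6Z)-8-{2-[(1Z)-3-chloro-2-methylprop-1-en-1-yl]-1,3-dioxolan-2-yl}-3,7-dimethylocta-2,6-dien-1-yl]oxy}diphenylsilane | ClC/C(C)=C\C1(C/C(C)=C\CC/C(C)=C/CO[Si](c2ccccc2)(c2ccccc2)C(C)(C)C)OCCO1
F5 | step 14 | (2E,6Z)-8-{2-[(1Z)-3-chloro-2-methylprop-1-en-1-yl]-1,3-dioxolan-2-yl}-3,7-dimethylocta-2,6-dien-1-ol | ClC/C(C)=C\C1(C/C(C)=C\CC/C(C)=C/CO)OCCO1
F6 | step 10 | methyl (2Z,6Z,10E)-12-[(tert-butyldiphenylsilyl)oxy]-4,4-dimethoxy-2,6,10-trimethyldodeca-2,6,10-trienoate | COC(=O)/C(C)=C\C(OC)(OC)C/C(C)=C\CC/C(C)=C/CO[Si](c1ccccc1)(c1ccccc1)C(C)(C)C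
F7 | step 19 | tert-butyl{[(6S,7S,8E,12Z)-9,13-dimethyl-6-(propan-2-yl)-1,4-dioxaspiro[4.9]tetradeca-8,12-dien-7-yl]oxy}dimethylsilane | O1CCOC12C/C(C)=C\CC/C(C)=C/[C@H](O[Si](C)(C)C(C)(C)C)[C@@H]2C(C)C
F8 | step 19 | (3Z,7E,9S,10S)-9-[(tert-butyldimethylsilyl)oxy]-3,7-dimethyl-10-(propan-2-yl)cyclodeca-3,7-dien-1-one | O=C1C/C(C)=C\CC/C(C)=C/[C@H](O[Si](C)(C)C(C)(C)C)[C@@H]1C(C)C
F9 | step 22 | dibutylstannylene acetal of 31 (O6,O8-bridged, not isolated) | CCCC[Sn]1(CCCC)O[C@@H]2C/C(C)=C\CC/C(C)=C/[C@H](O1)[C@@H]2C(C)C
F10 | step 22 | (1R,2S,3S,4E,8Z)-3-hydroxy-5,9-dimethyl-2-(propan-2-yl)cyclodeca-4,8-dien-1-yl 3,4,5-trimethoxybenzoate | COc1cc(C(=O)O[C@@H]2C/C(C)=C\CC/C(C)=C/[C@H](O)[C@@H]2C(C)C)cc(OC)c1OC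
A1 | alternative 1 | open-chain C4–C5 epoxide with Z alkene, 6-silyloxy, 7-isopropyl and 8-(4-methoxybenzyloxy) groups | CC[Si](CC)(CC)OC/C(C)=C\CC[C@]1(C)O[C@H]1[C@H](O[Si](C)(C)C(C)(C)C)[C@H](C(C)C)COCc1ccc(OC)cc1
A2 | alternative 1 | {[(2Z)-5-bromo-2-methylpent-2-en-1-yl]oxy}triethylsilane | CC[Si](CC)(CC)OC/C(C)=C\CCBr
A3 | alternative 1 | 4-[(tert-butyldimethylsilyl)oxy]-3-chloro-5-{[(4-methoxyphenyl)methoxy]methyl}-6-methylheptan-2-one | CC(=O)[C@H](Cl)[C@H](O[Si](C)(C)C(C)(C)C)[C@H](C(C)C)COCc1ccc(OC)cc1
A4 | alternative 2 | (1(10)E,4E)-cyclodecadienyl C10 enol triflate with 6-methoxymethoxy and 8-(4-methoxybenzyloxy) groups | COc1ccc(CO[C@@H]2C/C(OS(=O)(=O)C(F)(F)F)=C\CC/C(C)=C/[C@H](OCOC)[C@@H]2C(C)C)cc1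
A5 | alternative 2 | all-cis 1-vinyl-2-isopropenylcyclohexan-1-ol with 3-methoxymethoxy, 4-isopropyl and 5-(4-methoxybenzyloxy) groups | C=C[C@@]1(O)C[C@@H](OCc2ccc(OC)cc2)[C@@H](C(C)C)[C@@H](OCOC)[C@H]1C(C)=C
A6 | alternative 3 | 8-O-(tert-butyldimethylsilyl) (1(10)Z,4E)-germacradien-6-ol | CC(C)(C)[Si](C)(C)O[C@@H]1C/C(C)=C\CC/C(C)=C/[C@H](O)[C@@H]1C(C)C
A7 | alternative 3 | (5Z)-3-[(tert-butyldimethylsilyl)oxy]-5-methyl-2-(propan-2-yl)dec-5-en-9-ynal | C#CCC/C=C(C)\C[C@@H](O[Si](C)(C)C(C)(C)C)[C@@H](C(C)C)C=O
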